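## The problem

Target 18 is a diaryl ether with no stereocentre, so every difficulty is one of regiochemistry. Ring A is a 3,5-dibromo-2-methoxyphenyl group. Ring B is a phenol carrying, in order, OH at C1, the ether oxygen at C2, Br at C3, H at C4 and Br at C5 and C6. This pattern cannot come from brominating a 2-aryloxyphenol: the only unsubstituted carbon, C4, is para to the hydroxyl, and the bromines at C3 and C5 are meta to it. The ether oxygen joins a ring-B carbon flanked by OH and Br to a ring-A carbon flanked by OMe, so a late Ullmann or SNAr coupling would have to work at a doubly ortho-substituted centre and pick one halogen among several. Five aryl bromides must survive, which excludes hydrogenolysis, zerovalent palladium catalysts such as Pd(PPh3)4 that insert into C–Br, and alkyllithium reagents, and restricts halogen–metal exchange to conditions that tell iodine from bromine. The enabling feature is the contiguous triad C1–OH, C2–OAr, C3–Br of ring B. It is what an aryne across C2–C3 delivers when an oxygen nucleophile enters at C2 and a bromine electrophile at C3, provided the C1 substituent steers the nucleophile to its own side and can later become hydroxyl; a pinacolboryl group can do both.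

## Retrosynthesis

The ring-B numbering of 18 is used for all intermediates.

**C1–O of ring B.** The hydroxyl of 18 is traced back to the C1 pinacol boronate 17. An oxygen substituent at C1 would send a nucleophile to the far aryne carbon C3, and a free phenol would not survive a Grignard reagent. Boron reverses the bias and tolerates the organomagnesium chemistry. The forward step only asks for oxidation of a hindered aryl boronate without touching C–Br.

**O–C2 and C3–Br together.** Both bonds of 17 are cut at once, giving aryne 15 (formal triple bond C2–C3), the ring-A phenol 12 as its chloromagnesium salt 13, and a positive-bromine source. The competing cuts are weaker: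
- Cutting O–C1' of ring A would need a regiodefined monoether of a tribromocatechol.
- Cutting O–C2 alone would ask an Ullmann coupling to find one halogen on a fully substituted ring.

The double cut removes the most hindered bond and one bromine in a single operation and leaves the tetrasubstituted precursor 8, in which the C5 and C6 bromines are spectators. The forward reaction must do four things:
- exchange iodine selectively (8 to 14);
- lose triflate to form 15;
- add 13 at C2 rather than C3;
- brominate arylmagnesium 16.

**O–S and C–I of 8.** The triflate comes from phenol 7, and the iodine of 7 from phenol 6. In 6 the para position is brominated and one ortho carbon carries boron, so the hydroxyl can direct iodine only to the single free ortho carbon. The step must avoid attack at the boron-bearing carbon.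

**C–B of 6.** Phenol 6 is the deprotected form of MOM ether 5, made from 2 and borate 3 through aryllithium 4. The C–H between the MOM ether and bromine in 2 is the most acidic on the ring and the lithium is held there by both neighbours. 2 is the MOM ether of commercial 3,4-dibromophenol 1, which already holds the future C5 and C6 bromines in the right relation to oxygen.

**Ring A.** Phenol 12 is cut at C–O back to aldehyde 10 (Baeyer–Villiger oxidation through formate 11), and 10 at O–CH3 back to 3,5-dibromosalicylaldehyde 9. In 9 both bromines are in place and the two oxygens of the eventual catechol are distinct from the outset: one is a phenol to be methylated, the other is still a formyl carbon. Bromination of a bromine-free catechol monomethyl ether would instead place bromine para to the free hydroxyl, where 12 has none.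

## Roads not taken

**Alternative 1:** Ring B is built rather than substituted, by cutting C2–C3 and C5–C6.
- Forward step: the O-acetonyl ether of 12, 1-(3,5-dibromo-2-methoxyphenoxy)propan-2-one A1, would be condensed in aqueous NaOH with sodium nitromalonaldehyde A2. Both α-carbons of ketone A1 close onto the two formyl groups of A2, and the product would be 2-(3,5-dibromo-2-methoxyphenoxy)-4-nitrophenol A3.
- Merits: in nitrophenol A3 the ether and the C1 hydroxyl are present from the start and nitrogen sits exactly on C4. After reduction of A3 to 4-amino-2-(3,5-dibromo-2-methoxyphenoxy)phenol A4, the free ring-B carbons C3, C5 and C6 are all ortho to NH2 or OH. Exhaustive bromination to 4-amino-2,3,5-tribromo-6-(3,5-dibromo-2-methoxyphenoxy)phenol A5 and reductive removal of the nitrogen through its diazonium ion would then give 18 with no regiochemical question on ring B.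
- Length: with the two steps to 12 this is seven linear steps of known type. That is no longer than the longest sequence of the chosen route and two steps fewer in total, which has to be conceded.
- Weak points:
  - A2 is impact-sensitive, and its condensation with an unsymmetrical α-aryloxy ketone such as A1 is not a strong reaction.
  - A4 is a para-aminophenol, which an electrophilic bromine source can oxidise at nitrogen and oxygen instead of substituting the ring.
  - Ring A still has two open carbons, ortho and para to the aryloxy oxygen, during the tribromination.
  - Diazotisation of A5 can end in loss of the phenolic proton from the diazonium ion, and reduction to C4–H is then less dependable than an ordinary deamination.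
- Comparison: the chosen plan places every bromine by construction, needs no energetic reagent and no oxidation-prone aminophenol, and is convergent. It gives away certainty, since its key step is untested while each step here is of a known type.

**Alternative 2:** No ether bond is made late; the cut runs through four C–Br bonds (C3 and C5 of ring B, C3' and C5' of ring A).
- Forward step: the bromine-free ether 2-[3-amino-2-(benzyloxy)phenoxy]phenol A6 would be treated with four equivalents of an electrophilic bromine source. The amino group at C6 of ring B should send bromine to its ortho and para carbons (C5 and C3), and the free hydroxyl of the future ring A to its own ortho and para carbons. The product would be 2-[3-amino-2-(benzyloxy)-4,6-dibromophenoxy]-4,6-dibromophenol A7. O-Methylation of A7, Sandmeyer bromination and debenzylation would finish.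
- Merits: cheap reagents, only known reaction types, and the fifth bromine enters through the nitrogen of A7 at a defined carbon.
- Weak points:
  - Four substitutions on two rings of different reactivity must be achieved with one reagent charge.
  - On ring B, C4 is para to the benzyloxy group and is the one carbon that must stay C–H.
  - On ring A the aryloxy oxygen directs to the two carbons that must stay free.
  - The aniline can be oxidised.
  - The three operations after A7 each carry a selectivity issue: O- versus N-methylation, diazotisation of an amine flanked by OBn and Br, and benzyl ether cleavage without hydrogenolysis of C–Br.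
- Comparison: A6 itself needs an ether-forming step and a nitro reduction, so the length is about that of the chosen route. Nothing in this alternative is unprecedented, which is its advantage. The chosen plan offers a regiochemical outcome fixed by one substituent, the boryl group, instead of by the balance among five directing groups.

**Alternative 3:** Ring B is again constructed, by cutting C2–C3 and C1–C6.
- Forward step: 3,5-dibromo-2H-pyran-2-one A8 and 2-[(3,5-dibromo-2-methoxyphenoxy)ethynyl]-4,4,5,5-tetramethyl-1,3,2-dioxaborolane A9 would undergo [4+2] cycloaddition and decarboxylative aromatisation. The product would be 2-[3,5-dibromo-2-(3,5-dibromo-2-methoxyphenoxy)phenyl]-4,4,5,5-tetramethyl-1,3,2-dioxaborolane A10.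
- Merits: like the chosen plan it uses boron as a masked C1 hydroxyl, and two bromines arrive with pyrone A8. Polarity matching (the nucleophilic boron-bearing alkyne carbon of A9 to the electrophilic C6 of A8) argues for the needed orientation. Cycloadditions of alkynyl boronates with 2-pyrones also have closer precedent than the key step chosen here.
- Weak points:
  - A9 is an aryloxy ynol ether. Its usual preparation from a dichlorovinyl ether with two equivalents of alkyllithium is incompatible with the bromines of ring A.
  - The cycloaddition needs prolonged heating of a fragile alkyne.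
  - A10 lacks the C6 bromine. After oxidation to 3,5-dibromo-2-(3,5-dibromo-2-methoxyphenoxy)phenol A11, the last bromination must choose C6 (ortho to OH) over C4 (para to OH, hindered but electronically favoured). For phenol A11 this choice is not secured by any substituent.
- Comparison: the length is similar. The chosen plan has all five bromines in place when the key step is over and ends with a plain oxidation, whereas this road defers a regiochemical gamble to the final step.

Key step: step 8

Remark on the chemistry: compounds 1, 3 and 9 are treated as purchasable, and BrCCl2CCl2Br, a weighable solid, is chosen as the positive-bromine source for the arylmagnesium.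

## Route

Step 1
Reactants: 1 3,4-dibromophenol
Product: 2 1,2-dibromo-4-(methoxymethoxy)benzene
Conditions: NaH, MOMCl, DMF, 0 °C to rt
Reagents that add atoms: chloromethyl methyl ether, COCCl
Why: Williamson-type O-alkylation of the sodium phenoxide; the MOM ether protects the phenol against base and serves as the directing group for the next step.

Step 2
Reactants: 2 1,2-dibromo-4-(methoxymethoxy)benzene; 3 2-isopropoxy-4,4,5,5-tetramethyl-1,3,2-dioxaborolane
Product: 5 2-[2,3-dibromo-6-(methoxymethoxy)phenyl]-4,4,5,5-tetramethyl-1,3,2-dioxaborolane, via aryllithium 4 (not isolated)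
Conditions: LiN(iPr)2 (1.1 equiv), THF, −78 °C; then 3, −78 °C to rt; aq NH4Cl
Reagents that add atoms: none
Why: Directed ortho-lithiation at the C–H flanked by the MOM ether and bromine, the most acidic site; the amide base does not exchange bromine, and the doubly ortho-stabilised aryllithium 4 is the thermodynamic sink, so no halogen migration is expected at −78 °C. Electrophilic borylation with 3 and loss of isopropoxide then gives the pinacol boronate.

Step 3
Reactants: 5 2-[2,3-dibromo-6-(methoxymethoxy)phenyl]-4,4,5,5-tetramethyl-1,3,2-dioxaborolane
Product: 6 3,4-dibromo-2-(4,4,5,5-tetramethyl-1,3,2-dioxaborolan-2-yl)phenol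
Conditions: HCl (3 M in MeOH), THF, rt to 40 °C
Reagents that add atoms: none
Why: Acid-catalysed acetal exchange removes the MOM group as dimethoxymethane; the pinacol boronate is stable to methanolic acid at this temperature.

Step 4
Reactants: 6 3,4-dibromo-2-(4,4,5,5-tetramethyl-1,3,2-dioxaborolan-2-yl)phenol
Product: 7 3,4-dibromo-6-iodo-2-(4,4,5,5-tetramethyl-1,3,2-dioxaborolan-2-yl)phenol
Conditions: N-iodosuccinimide, TsOH·H2O (10 mol%), MeCN, 0 °C to rt, dark
Reagents that add atoms: N-iodosuccinimide, O=C1CCC(=O)N1I
Why: Electrophilic aromatic iodination directed by the hydroxyl to its only free ortho carbon (para carries bromine, the other ortho carbon carries boron); ring halogenation of hydroxyaryl pinacol boronates with retention of boron is a known reaction type.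

Step 5
Reactants: 7 3,4-dibromo-6-iodo-2-(4,4,5,5-tetramethyl-1,3,2-dioxaborolan-2-yl)phenol
Product: 8 3,4-dibromo-6-iodo-2-(4,4,5,5-tetramethyl-1,3,2-dioxaborolan-2-yl)phenyl trifluoromethanesulfonate
Conditions: Tf2O, pyridine, CH2Cl2, 0 °C
Reagents that add atoms: trifluoromethanesulfonic anhydride, O=S(=O)(OS(=O)(=O)C(F)(F)F)C(F)(F)F
Why: O-Sulfonylation of the phenol; Tf2O is small and reactive enough for a hydroxyl flanked by iodine and the boronate, and neither C–I nor C–B reacts with it.

Step 6
Reactants: 9 3,5-dibromo-2-hydroxybenzaldehyde
Product: 10 3,5-dibromo-2-methoxybenzaldehyde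
Conditions: MeI, K2CO3, DMF, rt
Reagents that add atoms: iodomethane, CI
Why: Williamson O-methylation of an acidic, bromine-flanked phenol; the aldehyde has no α-hydrogen and is inert to carbonate.

Step 7
Reactants: 10 3,5-dibromo-2-methoxybenzaldehyde
Product: 12 3,5-dibromo-2-methoxyphenol, via aryl formate 11 (not isolated)
Conditions: mCPBA, CH2Cl2, rt to 40 °C; then K2CO3, MeOH, rt
Reagents that add atoms: 3-chloroperoxybenzoic acid, O=C(OO)c1cccc(Cl)c1
Why: Baeyer–Villiger oxidation, in which the ortho-methoxyaryl group migrates in preference to hydride to give formate 11; methanolysis of the formate then frees the phenol without touching the methyl ether.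

Step 8
Reactants: 8 3,4-dibromo-6-iodo-2-(4,4,5,5-tetramethyl-1,3,2-dioxaborolan-2-yl)phenyl trifluoromethanesulfonate; 12 3,5-dibromo-2-methoxyphenol
Product: 17 2-[2,3,5-tribromo-6-(3,5-dibromo-2-methoxyphenoxy)phenyl]-4,4,5,5-tetramethyl-1,3,2-dioxaborolane, via chloromagnesium aryloxide 13 (not isolated), via magnesiated triflate 14 (not isolated), via aryne 15 (not isolated), via arylmagnesium adduct 16 (not isolated)
Conditions: 12 (2 equiv), iPrMgCl·LiCl (2 equiv), THF, 0 °C; 8, then iPrMgCl·LiCl (1.05 equiv), −78 to −30 °C; BrCCl2CCl2Br (3 equiv), −78 °C to rt
Reagents that add atoms: 1,2-dibromo-1,1,2,2-tetrachloroethane, ClC(Cl)(Br)C(Cl)(Cl)Br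
Why: Proposed new method: iodine–magnesium exchange at the iodine-bearing carbon of 8 (C3 in ring-B numbering) should be complete at −78 °C, long before any C–Br bond exchanges, and the ortho-magnesiated triflate 14 then loses MgCl(OTf) to give aryne 15 across C2–C3. The chloromagnesium aryloxide 13, present in excess and able to bind the vacant boron orbital of the neighbouring boronate, adds through oxygen at C2, and the resulting C3 arylmagnesium 16 is brominated by BrCCl2CCl2Br with loss of tetrachloroethene, so O–C2 and C3–Br form in one flask. No ring closes and no stereocentre arises. The closest known reaction types are the proximal-selective addition of amines to 3-borylarynes generated from 6-boryl-2-iodophenyl triflates with iPrMgCl·LiCl, and the addition of magnesium thiolates or amides to magnesium-generated arynes followed by electrophilic quench; an aryloxide nucleophile combined with a bromine quench has not been shown. The selectivity needed is attack at C2 rather than C3: the σ-donating boryl group at C1 distorts the aryne so that C2 is the more electrophilic terminus and can hand a boron-bound aryloxide on to it, C4–H exerts no bias, and the C5 and C6 bromines are meta or para to both termini and cancel. Chemoselectivity rests on iodine exchanging far faster than bromine, on all alkylmagnesium being consumed before 15 appears, and on 16 having no ortho leaving group, so it persists until the bromine source is added.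

Step 9
Reactants: 17 2-[2,3,5-tribromo-6-(3,5-dibromo-2-methoxyphenoxy)phenyl]-4,4,5,5-tetramethyl-1,3,2-dioxaborolane
Product: 18 2,3,5-tribromo-6-(3,5-dibromo-2-methoxyphenoxy)phenol
Conditions: 30% aq H2O2, NaOH, THF/H2O, 0 °C; then aq HCl
Reagents that add atoms: hydrogen peroxide, OO
Why: Oxidation of the aryl boronate: hydroperoxide adds to boron and the aryl group shifts from boron to oxygen, so the hydroxyl appears exactly at C1; aryl bromides, the methyl ether and the diaryl ether are inert to cold alkaline peroxide.

## Compound list

1 | 3,4-dibromophenol | Oc1ccc(Br)c(Br)c1 | starting material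
2 | 1,2-dibromo-4-(methoxymethoxy)benzene | COCOc1ccc(Br)c(Br)c1 | intermediate
3 | 2-isopropoxy-4,4,5,5-tetramethyl-1,3,2-dioxaborolane | CC(C)OB1OC(C)(C)C(C)(C)O1 | starting material
4 | [2,3-dibromo-6-(methoxymethoxy)phenyl]lithium | COCOc1ccc(Br)c(Br)c1[Li] | intermediate
5 | 2-[2,3-dibromo-6-(methoxymethoxy)phenyl]-4,4,5,5-tetramethyl-1,3,2-dioxaborolane | COCOc1ccc(Br)c(Br)c1B1OC(C)(C)C(C)(C)O1 | intermediate
6 | 3,4-dibromo-2-(4,4,5,5-tetramethyl-1,3,2-dioxaborolan-2-yl)phenol | Oc1ccc(Br)c(Br)c1B1OC(C)(C)C(C)(C)O1 | intermediate
7 | 3,4-dibromo-6-iodo-2-(4,4,5,5-tetramethyl-1,3,2-dioxaborolan-2-yl)phenol | Oc1c(I)cc(Br)c(Br)c1B1OC(C)(C)C(C)(C)O1 | intermediate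
8 | 3,4-dibromo-6-iodo-2-(4,4,5,5-tetramethyl-1,3,2-dioxaborolan-2-yl)phenyl trifluoromethanesulfonate | O=S(=O)(Oc1c(I)cc(Br)c(Br)c1B1OC(C)(C)C(C)(C)O1)C(F)(F)F | intermediate
9 | 3,5-dibromo-2-hydroxybenzaldehyde (3,5-dibromosalicylaldehyde) | O=Cc1cc(Br)cc(Br)c1O | starting material
10 | 3,5-dibromo-2-methoxybenzaldehyde | COc1c(Br)cc(Br)cc1C=O | intermediate
11 | 3,5-dibromo-2-methoxyphenyl formate | COc1c(Br)cc(Br)cc1OC=O | intermediate
12 | 3,5-dibromo-2-methoxyphenol | COc1c(Br)cc(Br)cc1O | intermediate
13 | chlorido(3,5-dibromo-2-methoxyphenolato)magnesium | COc1c(Br)cc(Br)cc1O[Mg]Cl | intermediate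
14 | chloro[4,5-dibromo-3-(4,4,5,5-tetramethyl-1,3,2-dioxaborolan-2-yl)-2-(trifluoromethylsulfonyloxy)phenyl]magnesium | O=S(=O)(Oc1c([Mg]Cl)cc(Br)c(Br)c1B1OC(C)(C)C(C)(C)O1)C(F)(F)F | intermediate
15 | 2-(2,3-dibromo-5,6-didehydrophenyl)-4,4,5,5-tetramethyl-1,3,2-dioxaborolane (aryne, formal triple bond between C2 and C3 of ring B) | CC1(C)OB(OC1(C)C)C1=C(Br)C(Br)=CC#C1 | intermediate
16 | chloro[4,5-dibromo-2-(3,5-dibromo-2-methoxyphenoxy)-3-(4,4,5,5-tetramethyl-1,3,2-dioxaborolan-2-yl)phenyl]magnesium | COc1c(Br)cc(Br)cc1Oc1c([Mg]Cl)cc(Br)c(Br)c1B1OC(C)(C)C(C)(C)O1 | intermediate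
17 | 2-[2,3,5-tribromo-6-(3,5-dibromo-2-methoxyphenoxy)phenyl]-4,4,5,5-tetramethyl-1,3,2-dioxaborolane | COc1c(Br)cc(Br)cc1Oc1c(Br)cc(Br)c(Br)c1B1OC(C)(C)C(C)(C)O1 | intermediate
18 | 2,3,5-tribromo-6-(3,5-dibromo-2-methoxyphenoxy)phenol | COc1c(Br)cc(Br)cc1Oc1c(Br)cc(Br)c(Br)c1O | target

## Step count and risks

Total step count: 9. Longest linear sequence: 7 steps (steps 1 to 5, then 8 and 9); steps 6 and 7 form the two-step branch to 12.

**Step 8 (key step, the one new method).**
- Risk: the hindered, electron-poor magnesium aryloxide may add too slowly, so that the aryne is consumed by oligomerisation or by attack of 16 on a second aryne. Addition may also leak to C3, or 16 may be protonated or scrambled by bromine–magnesium exchange before the bromine quench.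
- Fallback (known reaction types only): it sets out from 6 and returns at 17. Phenol 6 is brominated with N-bromosuccinimide at its free ortho carbon to give 3,4,6-tribromo-2-(4,4,5,5-tetramethyl-1,3,2-dioxaborolan-2-yl)phenol F1. Separately, commercial 2,4-dibromoanisole is iodinated ortho to the methoxy group (N-iodosuccinimide, TfOH) to 1,5-dibromo-3-iodo-2-methoxybenzene F2. F2 is oxidised at iodine to the trivalent state with mCPBA and TsOH and condensed with 1,3,5-trimethoxybenzene to (3,5-dibromo-2-methoxyphenyl)(2,4,6-trimethoxyphenyl)iodonium 4-methylbenzenesulfonate F3. Metal-free O-arylation of F1 with F3 (K2CO3, MeCN, 50 °C), in which the electron-rich trimethoxyphenyl group stays on iodine, closes the ether from the ring-A side and gives 17. The one-flask double functionalisation is lost, but the arylation of phenols with diaryliodonium salts is established.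

**Step 4.**
- Risk: the iodine electrophile may attack the boron-bearing carbon (iododeboronation), or the acid catalyst may cause protodeboronation, instead of substitution at the free ortho carbon.
- Fallback: it sets out from 1 and returns at 7, bringing iodine in before boron. Phenol 1 is mono-iodinated at its less hindered ortho carbon to 4,5-dibromo-2-iodophenol F4 and protected as 1,2-dibromo-4-iodo-5-(methoxymethoxy)benzene F5. F5 is magnesiated between the MOM ether and bromine with (2,2,6,6-tetramethylpiperidin-1-yl)magnesium chloride–lithium chloride (TMPMgCl·LiCl), which leaves C–I intact, to give chloro[2,3-dibromo-5-iodo-6-(methoxymethoxy)phenyl]magnesium F6. Binding of the magnesium amide to the MOM oxygen should favour this C–H over the one between bromine and iodine. Trapping with 3 gives 2-[2,3-dibromo-5-iodo-6-(methoxymethoxy)phenyl]-4,4,5,5-tetramethyl-1,3,2-dioxaborolane F7, and methanolic HCl then gives 7.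

**Step 2.**
- Risk: aryllithium 4 has bromine on the neighbouring carbon and may lose LiBr to an aryne on local warming; bromine migration between ring positions is the other concern.
- Fallback: it sets out from 2 and returns at 5, replacing the aryllithium by an arylmagnesium. Deprotonative magnesiation of 2 with TMPMgCl·LiCl at 0 °C gives chloro[2,3-dibromo-6-(methoxymethoxy)phenyl]magnesium F8, which does not expel bromide below room temperature, and F8 is borylated with 3 to give 5.

**Step 7.**
- Risk: hydride may migrate in place of the electron-poor dibromoaryl group, whose methoxy group is twisted out of conjugation by its two neighbours, leading to the benzoic acid and not the formate.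
- Fallback: it sets out from 10 and returns at 12, replacing the formyl hydrogen by a methyl group, so that the aryl group competes only against methyl, which does not migrate in its place. Addition of MeMgBr to 10 (THF, −78 to 0 °C, no bromine–magnesium exchange with a methyl Grignard reagent) gives racemic 1-(3,5-dibromo-2-methoxyphenyl)ethan-1-ol F9. Oxidation with Dess–Martin periodinane gives 1-(3,5-dibromo-2-methoxyphenyl)ethan-1-one F10. Baeyer–Villiger oxidation with mCPBA and CF3CO2H gives 3,5-dibromo-2-methoxyphenyl acetate F11, and methanolysis (K2CO3, MeOH) then gives 12.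

## Further compounds

F1 | step 8 | 3,4,6-tribromo-2-(4,4,5,5-tetramethyl-1,3,2-dioxaborolan-2-yl)phenol | Oc1c(Br)cc(Br)c(Br)c1B1OC(C)(C)C(C)(C)O1
F2 | step 8 | 1,5-dibromo-3-iodo-2-methoxybenzene | COc1c(Br)cc(Br)cc1I
F3 | step 8 | (3,5-dibromo-2-methoxyphenyl)(2,4,6-trimethoxyphenyl)iodonium 4-methylbenzenesulfonate | COc1c(Br)cc(Br)cc1[I+]c1c(OC)cc(OC)cc1OC.Cc1ccc(cc1)S(=O)(=O)[O-]
F4 | step 4 | 4,5-dibromo-2-iodophenol | Oc1cc(Br)c(Br)cc1I
F5 | step 4 | 1,2-dibromo-4-iodo-5-(methoxymethoxy)benzene | COCOc1cc(Br)c(Br)cc1I
F6 | step 4 | chloro[2,3-dibromo-5-iodo-6-(methoxymethoxy)phenyl]magnesium | COCOc1c(I)cc(Br)c(Br)c1[Mg]Cl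
F7 | step 4 | 2-[2,3-dibromo-5-iodo-6-(methoxymethoxy)phenyl]-4,4,5,5-tetramethyl-1,3,2-dioxaborolane | COCOc1c(I)cc(Br)c(Br)c1B1OC(C)(C)C(C)(C)O1
F8 | step 2 | chloro[2,3-dibromo-6-(methoxymethoxy)phenyl]magnesium | COCOc1ccc(Br)c(Br)c1[Mg]Cl
F9 | step 7 | racemic 1-(3,5-dibromo-2-methoxyphenyl)ethan-1-ol | COc1c(Br)cc(Br)cc1C(C)O
F10 | step 7 | 1-(3,5-dibromo-2-methoxyphenyl)ethan-1-one | COc1c(Br)cc(Br)cc1C(C)=O
F11 | step 7 | 3,5-dibromo-2-methoxyphenyl acetate | COc1c(Br)cc(Br)cc1OC(C)=O
A1 | alternative 1 | 1-(3,5-dibromo-2-methoxyphenoxy)propan-2-one | COc1c(Br)cc(Br)cc1OCC(C)=O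
A2 | alternative 1 | sodium nitromalonaldehyde | [Na+].[O-]C=C(C=O)[N+](=O)[O-]
A3 | alternative 1 | 2-(3,5-dibromo-2-methoxyphenoxy)-4-nitrophenol | COc1c(Br)cc(Br)cc1Oc1cc([N+](=O)[O-])ccc1O
A4 | alternative 1 | 4-amino-2-(3,5-dibromo-2-methoxyphenoxy)phenol | COc1c(Br)cc(Br)cc1Oc1cc(N)ccc1O
A5 | alternative 1 | 4-amino-2,3,5-tribromo-6-(3,5-dibromo-2-methoxyphenoxy)phenol | COc1c(Br)cc(Br)cc1Oc1c(Br)c(N)c(Br)c(Br)c1O
A6 | alternative 2 | 2-[3-amino-2-(benzyloxy)phenoxy]phenol | Oc1ccccc1Oc1cccc(N)c1OCc1ccccc1
A7 | alternative 2 | 2-[3-amino-2-(benzyloxy)-4,6-dibromophenoxy]-4,6-dibromophenol | Oc1c(Br)cc(Br)cc1Oc1c(Br)cc(Br)c(N)c1OCc1ccccc1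
A8 | alternative 3 | 3,5-dibromo-2H-pyran-2-one | O=C1OC=C(Br)C=C1Br
A9 | alternative 3 | 2-[(3,5-dibromo-2-methoxyphenoxy)ethynyl]-4,4,5,5-tetramethyl-1,3,2-dioxaborolane | COc1c(Br)cc(Br)cc1OC#CB1OC(C)(C)C(C)(C)O1
A10 | alternative 3 | 2-[3,5-dibromo-2-(3,5-dibromo-2-methoxyphenoxy)phenyl]-4,4,5,5-tetramethyl-1,3,2-dioxaborolane | COc1c(Br)cc(Br)cc1Oc1c(Br)cc(Br)cc1B1OC(C)(C)C(C)(C)O1
A11 | alternative 3 | 3,5-dibromo-2-(3,5-dibromo-2-methoxyphenoxy)phenol | COc1c(Br)cc(Br)cc1Oc1c(Br)cc(Br)cc1O
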